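Its constants are assumed.

In this flask L.Z and E together cannot pass 80.0% of the X charged: each L.Z takes one Z, and Z, the limiting reagent, is charged at 0.800 equiv.

    X ⇌ L, rate k1*(cs1 - [L]) while solid is left; crystals form when [L] > cs1 (cs1 = 0.11 M, k1 = 0.0137 s⁻¹)
    L + Z → L.Z (k2 = 0.306 L mol⁻¹ s⁻¹)
    E ⇌ L.Z, rate k3*(cs3 - [L.Z]) while solid is left; crystals form when [L.Z] > cs3 (cs3 = 0.069 M, k3 = 0.480 s⁻¹)

X 0.20 M; Z 0.800 equiv; time 4.0 min

- alder: doubling the solubility in step 1, all else as stated
- maple: doubling the solubility in step 3, all else as stated
- birch: doubling the dissolution coefficient of step 3, all else as stated
- elm: doubling the amount of Z, all else as stated

- what is said of L.Z includes E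
- X, E is a solid; its amount is given per volume of the solution
- at the start none of X is in solution
- L means what is dissolved; the solid is not counted in it
- run time (flask): 4.0 min

- amount of L.Z and E together at 4.0 min, in percent of the X charged
- concentration of L in solution at 1.0 min, in percent of saturation
- the change that raises the amount of L.Z and E together at 4.0 min, in percent of the X charged most ("none" if none brings more than 2 percentage points) (alder / maple / birch / elm / none)
- amount of L.Z and E together at 4.0 min, in percent of the X charged, after maple

The hunch was that slowly dissolving X holds the figure down, and a count of turnovers tests it. Dissolution coefficient times solubility times time, divided by the charge, gives 1.81: this is the delivery count, the number of whole charges of X that dissolving can carry over in the given time into a solution kept empty.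

But the solution is not empty. L goes on to L.Z with a half-life of 0.24 min at Z as charged, short against the 4.0 min of the run. Balancing that loss against the dissolving puts [L] near 21.9% of saturation while Z is close to its charge, and somewhat higher as Z falls. Dissolving then keeps the remaining share of its full speed, so the net count is 1.41, more than one, and the reckoning has X gone near 2.83 min.

The hunch therefore fails in this flask: the yield stands below 80.0% by whatever Z is still unbound, and the reckoning commits to a figure close under that cap. Doubling Z lifts the cap, doubling the first solubility can only close the gap beneath it, and the two changes to the dissolving of E move product between L.Z and E without changing their sum. So elm should win, and maple should leave the yield where it was.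

The forecast gives 75%, 25.5%, elm and 75%, holding that “Step 3 only moves product between dissolved and solid forms”. The flask gives 75.3%, 25.1%, elm with a gain of 24 percentage points against 3 points for alder, and 75.3% after maple.

At 1.38 min the half-life of L by its reaction with Z is 0.41 min, short against the 4.0 min of the run. In this flask at 4.00 min, X stands at 0% while Z keeps 5.9% of its charge, so the reading to watch is Z rather than the solid. For the same flask read at 1.0 min, the net count scaled to that time gives 35.3% of the charge dissolved. The computed flask at that time holds solid X at 62.6%, so 37.4% has dissolved, with L.Z at 23.6%.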